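**Plan** (terpenoid numbering: ring A = C1–C5 and C10, ring B = C5–C10; C4 gem-dimethyl, C10 angular methyl, C8 carbinol, C9 carries C11–C22)
Feature used: the quaternary C4 is bonded to the fusion carbon C5, and C5 is 1,3 to C7; with a carbonyl at C7 the ring B alkene C5=C6 is an enone with C5 as β-carbon, so a tertiary C4 radical on the C1–C3 tether from the quaternary C10 can close ring A only cis.
Cuts, retrosynthetically: C12–C13 (sp3–sp2 coupling, C13–C22 from geranylacetone); the C7 oxygen (put back as the activating ketone); C4–C5 (radical closure of ring A); C8–O and C8–CH3 (enolate chemistry); C9–C11 (conjugate vinylation); ring B (annulation of melonal with methyl vinyl ketone).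
Forward: ring B is built and given C8, C9 and C10 (steps 1–5), ring A is closed onto it (step 6), C7 is deoxygenated (steps 7–9), and the chain is joined last (steps 10–12).
Stereochemistry: C9 and C10 from a catalyst-controlled desymmetrisation of a prochiral dienone, C8 from enolate hydroxylation anti to the C9 vinyl group, C5 from C10 through the tether, alkene geometry from (E)-geranylacetone and a syn carbometallation.

Key step: step 6

Assumption: commercial melonal is racemic (its stereocentre is erased in step 2) and (E)-geranylacetone is used as the geometrically pure E isomer.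

**Step 1**
Reactants: 1 melonal (2,6-dimethylhept-5-enal, racemic); 2 methyl vinyl ketone
Product: 4 rac-4-methyl-4-(4-methylpent-3-en-1-yl)cyclohex-2-en-1-one, via keto aldehyde 3 (not isolated)
Conditions: KOH (0.2 equiv), MeOH, 0 °C then 60 °C
Reagents that add atoms: none
Why: Robinson annulation, in which the aldehyde enolate adds to the enone (Michael reaction) and keto aldehyde 3, whose aldehyde has no α-hydrogen left, can condense only through the methyl ketone to the six-membered enone; the quaternary carbon (later C10) forms racemic, which is harmless because step 2 removes its chirality.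

**Step 2**
Reactants: 4 rac-4-methyl-4-(4-methylpent-3-en-1-yl)cyclohex-2-en-1-one
Product: 6 4-methyl-4-(4-methylpent-3-en-1-yl)cyclohexa-2,5-dien-1-one, via silyl dienol ether 5 (not isolated)
Conditions: LiN(iPr)2, Me3SiCl, THF, −78 °C; then Pd(OAc)2 (1.0 equiv), MeCN, rt
Reagents that add atoms: none
Why: Saegusa–Ito dehydrogenation, in which kinetic deprotonation can occur only at the α′-CH2 (the γ-carbon is quaternary) and palladation of 5 by divalent palladium followed by β-hydride elimination gives the cross-conjugated dienone; the former stereocentre becomes prochiral and the isolated trisubstituted alkene should be inert.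

**Step 3**
Reactants: 6 4-methyl-4-(4-methylpent-3-en-1-yl)cyclohexa-2,5-dien-1-one; 7 potassium vinyltrifluoroborate
Product: 8 (4S,5R)-5-ethenyl-4-methyl-4-(4-methylpent-3-en-1-yl)cyclohex-2-en-1-one
Conditions: [RhCl(C2H4)2]2 (2.5 mol %), (R,R)-2,5-diphenylbicyclo[2.2.2]octa-2,5-diene (5.5 mol %), KOH (0.5 equiv), 7 (1.2 equiv), 1,4-dioxane/H2O 10:1, 50 °C
Reagents that add atoms: none
Why: Hayashi–Miyaura rhodium-catalysed asymmetric conjugate addition used as a desymmetrisation, in which the chiral diene on monovalent rhodium fixes the enantioface of the enone C=C that is vinylated (C9 = ring C5, R; the antipodal ligand would be used if the sense proved opposite), and the vinyl–rhodium unit, lying across the ring, should choose the face carrying CH3 over the face carrying the three-carbon chain, so that of the two enantiotopic alkenes the one giving vinyl cis to CH3 reacts (C10 = ring C4, S); the small excess of 7 limits a second addition to the more hindered enone of 8.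

**Step 4**
Reactants: 8 (4S,5R)-5-ethenyl-4-methyl-4-(4-methylpent-3-en-1-yl)cyclohex-2-en-1-one
Product: 10 (4S,5S)-5-ethenyl-4,6-dimethyl-4-(4-methylpent-3-en-1-yl)cyclohex-2-en-1-one (both C6 epimers), via lithium dienolate 9 (not isolated)
Conditions: LiN(iPr)2, THF, −78 °C; MeI, −78 to −20 °C
Reagents that add atoms: iodomethane, CI
Why: kinetic α′-enolate alkylation, in which the base can deprotonate 8 only at ring C6 (C8 of the target) and dienolate 9 is methylated on carbon by SN2; the configuration of the new centre is irrelevant because it is enolised again in step 5.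

**Step 5**
Reactants: 10 (4S,5S)-5-ethenyl-4,6-dimethyl-4-(4-methylpent-3-en-1-yl)cyclohex-2-en-1-one
Product: 12 (4S,5R,6S)-5-ethenyl-6-hydroxy-4,6-dimethyl-4-(4-methylpent-3-en-1-yl)cyclohex-2-en-1-one, via potassium enolate 11 (not isolated)
Conditions: KN(SiMe3)2, THF, −78 °C; 2-(phenylsulfonyl)-3-phenyloxaziridine, −78 °C; aq NH4Cl at −78 °C
Reagents that add atoms: 2-(phenylsulfonyl)-3-phenyloxaziridine, O=S(=O)(N1OC1c1ccccc1)c1ccccc1
Why: Davis hydroxylation of a tetrasubstituted enolate, in which oxygen is transferred to C8 of 11 on the face opposite the neighbouring C9 vinyl group (the other face is screened either by that vinyl group or, in the alternative half-chair, by the axial C10 methyl), so OH ends trans and CH3 cis to vinyl (ring C6, S); the cold quench should keep the tertiary α-ketol from rearranging.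

**Step 6**
Reactants: 12 (4S,5R,6S)-5-ethenyl-6-hydroxy-4,6-dimethyl-4-(4-methylpent-3-en-1-yl)cyclohex-2-en-1-one
Product: 13 (3S,4R,4aS,8aR)-4-ethenyl-3-hydroxy-3,4a,8,8-tetramethyl-3,4,4a,5,6,7,8,8a-octahydronaphthalen-2(1H)-one (cis-fused)
Conditions: Fe(acac)3 (0.3 equiv), PhSiH3 (2.5 equiv), EtOH/HOCH2CH2OH 5:1, 60 °C, 0.02 M
Reagents that add atoms: none
Why: The iron hydride formed from Fe(acac)3 (trivalent iron) and PhSiH3 in ethanol transfers a hydrogen atom to C3, the less substituted carbon of the trisubstituted alkene, the tertiary C4 radical adds to C5, the β-carbon of the ring B enone, and the α-keto radical at C6 is reduced by divalent iron to the enolate and protonated by the solvent. The closest known reaction type is the iron-catalysed reductive coupling of an alkene with an enone by hydrogen atom transfer (a Giese addition started by a metal hydride), known intramolecularly to give cis-fused decalones from 4-alkenylcyclohex-2-enones. Ring A closes in the 6-exo-trig mode through the new C4–C5 bond. The new stereocentre C5 is controlled by C10: the radical must approach perpendicular to the enone plane while its tether leaves C10 equatorially, which is possible only from the tether face, so C4 adds α and C5–H ends β, cis to the C10 methyl group (5R, cis-decalin). The step needs hydrogen atom transfer to the trisubstituted alkene rather than to the vinyl group or the enone, which is secured because the electron-rich trisubstituted alkene gives a tertiary radical and reacts fastest, the vinyl group is monosubstituted and flanked by two fully substituted carbons, closure of the C4 radical onto it would be 7-exo or 8-endo, and PhSiH3 is limited and the solution dilute. C8, C9 and C10 are not epimerisable under these conditions.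

**Step 7**
Reactants: 13 cis-fused ketol
Product: 14 (1R,2S,3S,4aR,8aS)-1-ethenyl-2,5,5,8a-tetramethyldecahydronaphthalene-2,3-diol (7β,8α-diol in terpenoid numbering)
Conditions: Me4NBH(OAc)3 (4 equiv), MeCN/AcOH 1:1, −20 °C to rt
Reagents that add atoms: none
Why: hydroxyl-directed (Saksena–Evans) reduction, in which the tertiary C8 hydroxyl exchanges onto boron and delivers hydride intramolecularly to the α face of the C7 ketone, so the new C7 hydroxyl is β and trans-diaxial to the C8 hydroxyl (C7, S); the vinyl group should not react.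

**Step 8**
Reactants: 14 7β,8α-diol
Product: 15 (2S,3S,4R,4aS,8aR)-4-ethenyl-3-hydroxy-3,4a,8,8-tetramethyldecahydronaphthalen-2-yl methanesulfonate
Conditions: MsCl (1.2 equiv), Et3N, CH2Cl2, −20 °C
Reagents that add atoms: methanesulfonyl chloride, CS(=O)(=O)Cl
Why: selective sulfonylation, in which the secondary C7 hydroxyl is mesylated while the tertiary C8 hydroxyl, flanked by two fully substituted carbons, should stay free at low temperature; no stereocentre changes.

**Step 9**
Reactants: 15 C7 mesylate
Product: 17 (1R,2R,4aR,8aS)-1-ethenyl-2,5,5,8a-tetramethyldecahydronaphthalen-2-ol, via 7α,8α-epoxide 16 (not isolated)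
Conditions: LiEt3BH (4 equiv), THF, 0 to 50 °C
Reagents that add atoms: none
Why: reductive removal of a β-hydroxy sulfonate through its epoxide, in which hydride first deprotonates the C8 hydroxyl, the alkoxide displaces the antiperiplanar C7 mesylate (inversion at C7, C8–O bond untouched) to give 16, and a second hydride opens the trisubstituted epoxide by SN2 at the less substituted C7, leaving C7 as CH2 and the C8 carbinol with its configuration retained.

**Step 10**
Reactants: 18 (E)-geranylacetone
Product: 20 (5E)-6,10-dimethylundeca-5,9-dien-1-yne, via enol phosphate 19 (not isolated)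
Conditions: LiN(iPr)2 (1.05 equiv), THF, −78 °C; ClP(O)(OEt)2; then LiN(iPr)2 (2.3 equiv), −78 °C to rt
Reagents that add atoms: none
Why: ketone-to-alkyne conversion through an enol phosphate, in which kinetic deprotonation at the methyl group gives terminal enol phosphate 19 and further amide base eliminates diethyl phosphate (E2) and holds the product as its acetylide; the trisubstituted alkenes and the 5E geometry are untouched.

**Step 11**
Reactants: 20 (5E)-6,10-dimethylundeca-5,9-dien-1-yne
Product: 22 (1E,5E)-1-iodo-2,6,10-trimethylundeca-1,5,9-triene, via alkenylalane 21 (not isolated)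
Conditions: AlMe3 (2.5 equiv), Cp2ZrCl2 (0.3 equiv), CH2Cl2, 0 °C to rt; then I2, THF, −30 to 0 °C
Reagents that add atoms: trimethylaluminium, C[Al](C)C; iodine, II
Why: zirconium-catalysed carboalumination (Negishi) followed by iodinolysis, in which Me–Al adds syn across the terminal alkyne with aluminium on the terminal carbon to give the (E)-alkenylalane 21 and iodine replaces aluminium with retention, fixing the E geometry of the future C13=C14 bond.

**Step 12**
Reactants: 17 (1R,2R,4aR,8aS)-1-ethenyl-2,5,5,8a-tetramethyldecahydronaphthalen-2-ol; 22 (1E,5E)-1-iodo-2,6,10-trimethylundeca-1,5,9-triene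
Product: 24 (1R,2R,4aR,8aS)-2,5,5,8a-tetramethyl-1-[(3E,7E)-4,8,12-trimethyltrideca-3,7,11-trien-1-yl]decahydronaphthalen-2-ol (target), via alkylborane 23 (not isolated)
Conditions: 9-BBN dimer (2.5 equiv B–H), THF, rt; then 22, PdCl2(dppf) (5 mol %), 3 M aq NaOH, THF, 50 °C
Reagents that add atoms: none
Why: hydroboration and B-alkyl Suzuki–Miyaura coupling, in which 9-BBN adds anti-Markovnikov to the only alkene of 17 to give primary alkylborane 23, its hydroxide ate complex transmetallates to the alkenylpalladium species formed by oxidative addition of 22 to zerovalent palladium, and reductive elimination joins C12 to C13 with retention of the alkene geometry; no stereocentre is touched.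

**Compound list**
1 | melonal (2,6-dimethylhept-5-enal, racemic) | CC(C)=CCCC(C)C=O | starting material
2 | methyl vinyl ketone (but-3-en-2-one) | CC(=O)C=C | starting material
3 | 2,6-dimethyl-2-(3-oxobutyl)hept-5-enal (racemic) | CC(C)=CCCC(C)(C=O)CCC(C)=O | intermediate (not isolated)
4 | rac-4-methyl-4-(4-methylpent-3-en-1-yl)cyclohex-2-en-1-one | CC(C)=CCCC1(C)C=CC(=O)CC1 | intermediate
5 | trimethyl{[4-methyl-4-(4-methylpent-3-en-1-yl)cyclohexa-1,5-dien-1-yl]oxy}silane | CC(C)=CCCC1(C)C=CC(O[Si](C)(C)C)=CC1 | intermediate (not isolated)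
6 | 4-methyl-4-(4-methylpent-3-en-1-yl)cyclohexa-2,5-dien-1-one | CC(C)=CCCC1(C)C=CC(=O)C=C1 | intermediate
7 | potassium vinyltrifluoroborate | C=C[B-](F)(F)F.[K+] | starting material
8 | (4S,5R)-5-ethenyl-4-methyl-4-(4-methylpent-3-en-1-yl)cyclohex-2-en-1-one | C=C[C@@H]1[C@@](C)(CCC=C(C)C)C=CC(=O)C1 | intermediate
9 | lithium dienolate of 8 | C=C[C@@H]1[C@@](C)(CCC=C(C)C)C=CC([O-])=C1.[Li+] | intermediate (not isolated)
10 | (4S,5S)-5-ethenyl-4,6-dimethyl-4-(4-methylpent-3-en-1-yl)cyclohex-2-en-1-one (both C6 epimers) | C=C[C@@H]1[C@@](C)(CCC=C(C)C)C=CC(=O)C1C | intermediate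
11 | potassium enolate of 10 | C=C[C@@H]1[C@@](C)(CCC=C(C)C)C=CC([O-])=C1C.[K+] | intermediate (not isolated)
12 | (4S,5R,6S)-5-ethenyl-6-hydroxy-4,6-dimethyl-4-(4-methylpent-3-en-1-yl)cyclohex-2-en-1-one | C=C[C@@H]1[C@@](C)(CCC=C(C)C)C=CC(=O)[C@@]1(C)O | intermediate (precursor of the key step)
13 | (3S,4R,4aS,8aR)-4-ethenyl-3-hydroxy-3,4a,8,8-tetramethyl-3,4,4a,5,6,7,8,8a-octahydronaphthalen-2(1H)-one | C=C[C@@H]1[C@@]2(C)CCCC(C)(C)[C@H]2CC(=O)[C@@]1(C)O | intermediate (product of the key step)
14 | (1R,2S,3S,4aR,8aS)-1-ethenyl-2,5,5,8a-tetramethyldecahydronaphthalene-2,3-diol | C=C[C@@H]1[C@@]2(C)CCCC(C)(C)[C@H]2C[C@H](O)[C@@]1(C)O | intermediate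
15 | (2S,3S,4R,4aS,8aR)-4-ethenyl-3-hydroxy-3,4a,8,8-tetramethyldecahydronaphthalen-2-yl methanesulfonate | C=C[C@@H]1[C@@]2(C)CCCC(C)(C)[C@H]2C[C@H](OS(C)(=O)=O)[C@@]1(C)O | intermediate
16 | 7α,8α-epoxide of the cis-decalin (oxirane on the face of the C8–O bond; C9 vinyl, C10 methyl and C5–H all β) | C=C[C@@H]1[C@@]2(C)CCCC(C)(C)[C@H]2C[C@H]3O[C@]31C | intermediate (not isolated)
17 | (1R,2R,4aR,8aS)-1-ethenyl-2,5,5,8a-tetramethyldecahydronaphthalen-2-ol | C=C[C@@H]1[C@@]2(C)CCCC(C)(C)[C@H]2CC[C@@]1(C)O | intermediate
18 | (E)-geranylacetone ((5E)-6,10-dimethylundeca-5,9-dien-2-one) | CC(C)=CCC/C(C)=C/CCC(C)=O | starting material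
19 | diethyl (5E)-6,10-dimethylundeca-1,5,9-trien-2-yl phosphate | CC(C)=CCC/C(C)=C/CCC(=C)OP(=O)(OCC)OCC | intermediate (not isolated)
20 | (5E)-6,10-dimethylundeca-5,9-dien-1-yne | CC(C)=CCC/C(C)=C/CCC#C | intermediate
21 | dimethyl[(1E,5E)-2,6,10-trimethylundeca-1,5,9-trien-1-yl]alumane | CC(C)=CCC/C(C)=C/CC/C(C)=C/[Al](C)C | intermediate (not isolated)
22 | (1E,5E)-1-iodo-2,6,10-trimethylundeca-1,5,9-triene | CC(C)=CCC/C(C)=C/CC/C(C)=C/I | intermediate
23 | 9-{2-[(1R,2R,4aR,8aS)-2-hydroxy-2,5,5,8a-tetramethyldecahydronaphthalen-1-yl]ethyl}-9-borabicyclo[3.3.1]nonane | C1CCC2CCCC1B2CC[C@@H]1[C@@]2(C)CCCC(C)(C)[C@H]2CC[C@@]1(C)O | intermediate (not isolated)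
24 | (1R,2R,4aR,8aS)-2,5,5,8a-tetramethyl-1-[(3E,7E)-4,8,12-trimethyltrideca-3,7,11-trien-1-yl]decahydronaphthalen-2-ol | CC(C)=CCC/C(C)=C/CC/C(C)=C/CC[C@@H]1[C@@]2(C)CCCC(C)(C)[C@H]2CC[C@@]1(C)O | target

**Count**
Total: 12 steps. Longest linear sequence: 10 steps (steps 1–9 and 12); steps 10–11 make the chain fragment.

**Steps most likely to fail**

Step 3. The catalyst may not tell the methyl face from the chain face at C10, giving a mixture of C4 epimers of 8, and a second vinylation may compete. The fallback builds the C9/C10 pair by alkylation trans to an existing substituent instead of by face selection. It sets out from 7 and rejoins at 8. Rhodium-catalysed asymmetric addition of 7 to commercial 2-methylcyclohex-2-en-1-one (same catalyst type but with (S,S)-2,5-diphenylbicyclo[2.2.2]octa-2,5-diene, higher temperature) should give (3R)-3-ethenyl-2-methylcyclohexan-1-one F1. Thermodynamic silylation (Me3SiCl, NaI, Et3N, MeCN) should give trimethyl{[(3R)-3-ethenyl-2-methylcyclohex-1-en-1-yl]oxy}silane F2. MeLi followed by 5-iodo-2-methylpent-2-ene and HMPA should alkylate the regiodefined enolate anti to the vinyl group to give (2R,3R)-3-ethenyl-2-methyl-2-(4-methylpent-3-en-1-yl)cyclohexan-1-one F3. Saegusa–Ito oxidation should give (5R,6R)-5-ethenyl-6-methyl-6-(4-methylpent-3-en-1-yl)cyclohex-2-en-1-one F4. Nucleophilic epoxidation (H2O2, NaOH, MeOH) should give (3R,4R)-4-ethenyl-3-methyl-3-(4-methylpent-3-en-1-yl)-7-oxabicyclo[4.1.0]heptan-2-one F5. Wharton transposition (N2H4·H2O, AcOH) should give (4S,5R)-5-ethenyl-4-methyl-4-(4-methylpent-3-en-1-yl)cyclohex-2-en-1-ol F6, and MnO2 oxidation returns to 8.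

Step 6. Hydrogen atom transfer may also reach the vinyl group, or the enone may be reduced before ring closure. The fallback makes the same C4 radical by halogen abstraction; it sets out from 12 and rejoins at 13. Markovnikov addition of HBr (HBr in AcOH, CH2Cl2, −20 °C) to the trisubstituted alkene should give (4S,5R,6S)-4-(4-bromo-4-methylpentyl)-5-ethenyl-6-hydroxy-4,6-dimethylcyclohex-2-en-1-one F7. Bu3SnH with AIBN (slow addition, benzene, 80 °C) should then close ring A by the same 6-exo conjugate addition.

Step 9. Displacement at the hindered C7 may stall, or the epoxide may open or eliminate in another sense. The fallback removes the C7 oxygen by a radical (Barton–McCombie) path; it sets out from 14 and rejoins at 17. 1,1′-Thiocarbonyldiimidazole (DMAP, ClCH2CH2Cl, 60 °C) should acylate only the secondary hydroxyl, because the trans-diaxial diol cannot close to a cyclic thionocarbonate, giving O-[(2S,3S,4R,4aS,8aR)-4-ethenyl-3-hydroxy-3,4a,8,8-tetramethyldecahydronaphthalen-2-yl] 1H-imidazole-1-carbothioate F8. Bu3SnH with AIBN (toluene, 110 °C) should replace C7–O by C7–H.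

**Further compounds**
F1 | step 3 | (3R)-3-ethenyl-2-methylcyclohexan-1-one (C2 epimers) | C=C[C@@H]1C(C)C(=O)CCC1
F2 | step 3 | trimethyl{[(3R)-3-ethenyl-2-methylcyclohex-1-en-1-yl]oxy}silane | C=C[C@@H]1C(C)=C(O[Si](C)(C)C)CCC1
F3 | step 3 | (2R,3R)-3-ethenyl-2-methyl-2-(4-methylpent-3-en-1-yl)cyclohexan-1-one | C=C[C@@H]1[C@@](C)(CCC=C(C)C)C(=O)CCC1
F4 | step 3 | (5R,6R)-5-ethenyl-6-methyl-6-(4-methylpent-3-en-1-yl)cyclohex-2-en-1-one | C=C[C@@H]1[C@@](C)(CCC=C(C)C)C(=O)C=CC1
F5 | step 3 | (3R,4R)-4-ethenyl-3-methyl-3-(4-methylpent-3-en-1-yl)-7-oxabicyclo[4.1.0]heptan-2-one (epoxide on either face) | C=C[C@@H]1[C@@](C)(CCC=C(C)C)C(=O)C2OC2C1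
F6 | step 3 | (4S,5R)-5-ethenyl-4-methyl-4-(4-methylpent-3-en-1-yl)cyclohex-2-en-1-ol (C1 epimers) | C=C[C@@H]1[C@@](C)(CCC=C(C)C)C=CC(O)C1
F7 | step 6 | (4S,5R,6S)-4-(4-bromo-4-methylpentyl)-5-ethenyl-6-hydroxy-4,6-dimethylcyclohex-2-en-1-one | C=C[C@@H]1[C@@](C)(CCCC(C)(C)Br)C=CC(=O)[C@@]1(C)O
F8 | step 9 | O-[(2S,3S,4R,4aS,8aR)-4-ethenyl-3-hydroxy-3,4a,8,8-tetramethyldecahydronaphthalen-2-yl] 1H-imidazole-1-carbothioate | C=C[C@@H]1[C@@]2(C)CCCC(C)(C)[C@H]2C[C@H](OC(=S)n3ccnc3)[C@@]1(C)O
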